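Ring C of the isoflavone is disconnected at O1–C8a and C4–C4a. The two ring A carbons involved are neighbours, C8a beside the unsubstituted C8 and C4a beside the C5 oxygen, which is exactly the polarity of a 3-alkoxybenzyne. In one fluoride-triggered operation the enol oxygen of a ring B alpha-formyl arylacetate adds to the aryne at C8a and the aryl anion formed at C4a captures the ester, closing the pyranone and joining both fragments. The precursor is an ortho-silylaryl triflate of a 2-alkylphloroglucinol dibenzyl ether, with the silylated hydroxy-isopentyl chain already fixed between the two ring oxygens (the future C6), and a benzyl-protected methyl 2-aryl-3-hydroxyacrylate.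

Key step: step 11

Remark: the target is taken to be luteone hydrate, the tertiary alcohol drawn by the SMILES; it has no stereocentre, so no stereocontrol is required.

Step 1
Reactants: 1 3,5-bis(benzyloxy)phenol
Product: 2 2,6-bis(benzyloxy)-4-hydroxybenzaldehyde
Conditions: POCl3, DMF, MeCN, 0 °C to rt; then H2O; chromatography
Reagents that add atoms: N,N-dimethylformamide CN(C)C=O; water O
Why: Vilsmeier–Haack formylation of a phloroglucinol-type ring should go mainly para to the free hydroxyl (the carbon between the two benzyloxy groups), as it does with 3,5-dimethoxyphenol, and the less polar, chelated ortho-hydroxy aldehyde isomer is removed on silica.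

Step 2
Reactants: 2 2,6-bis(benzyloxy)-4-hydroxybenzaldehyde; 3 methyl (triphenylphosphoranylidene)acetate
Product: 4 methyl (E)-3-[2,6-bis(benzyloxy)-4-hydroxyphenyl]prop-2-enoate
Conditions: toluene, 110 °C
Reagents that add atoms: none
Why: Wittig olefination with a stabilised ylide, which is too weakly basic to deprotonate the phenol, should give the E-cinnamate on heating; the geometry is of no consequence because the alkene is reduced next.

Step 3
Reactants: 4 methyl (E)-3-[2,6-bis(benzyloxy)-4-hydroxyphenyl]prop-2-enoate
Product: 5 methyl 3-[2,6-bis(benzyloxy)-4-hydroxyphenyl]propanoate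
Conditions: TsNHNH2 (excess, in portions), NaOAc, DME/H2O, reflux
Reagents that add atoms: none
Why: Diimide reduction (diimide made in the flask from tosylhydrazide) transfers hydrogen only to the C=C bond, so the benzyl ethers, which would not survive catalytic hydrogenation, and the ester are left alone.

Step 4
Reactants: 5 methyl 3-[2,6-bis(benzyloxy)-4-hydroxyphenyl]propanoate
Product: 6 4-[2,6-bis(benzyloxy)-4-hydroxyphenyl]-2-methylbutan-2-ol
Conditions: MeMgBr (4 equiv), THF, 0 °C to rt; aq NH4Cl
Reagents that add atoms: methylmagnesium bromide C[Mg]Br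
Why: Double Grignard addition to the ester gives the tertiary alcohol; one further equivalent is consumed by the phenol, whose magnesium phenoxide is inert.

Step 5
Reactants: 6 4-[2,6-bis(benzyloxy)-4-hydroxyphenyl]-2-methylbutan-2-ol
Product: 7 4-[2,6-bis(benzyloxy)-3-bromo-4-hydroxyphenyl]-2-methylbutan-2-ol
Conditions: NBS (1.0 equiv), CH2Cl2, −78 to 0 °C
Reagents that add atoms: N-bromosuccinimide O=C1CCC(=O)N1Br
Why: Electrophilic aromatic bromination can only reach the two equivalent ring carbons ortho to the hydroxyl, so one equivalent of NBS at low temperature should give a single monobromide.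

Step 6
Reactants: 7 4-[2,6-bis(benzyloxy)-3-bromo-4-hydroxyphenyl]-2-methylbutan-2-ol
Product: 8 [3,5-bis(benzyloxy)-2-bromo-4-[3-methyl-3-(trimethylsilyloxy)butyl]phenoxy]trimethylsilane
Conditions: HMDS, TMSCl, THF, 60 °C; filter, evaporate (no aqueous work-up)
Reagents that add atoms: hexamethyldisilazane C[Si](C)(C)N[Si](C)(C)C; chlorotrimethylsilane C[Si](C)(C)Cl
Why: Silylation of the phenol and the tertiary alcohol in one operation provides the O-silyl group needed for the next step and masks the alcohol; the only by-product is a filterable salt, so the water-sensitive aryl silyl ether is never exposed to water.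

Step 7
Reactants: 8 [3,5-bis(benzyloxy)-2-bromo-4-[3-methyl-3-(trimethylsilyloxy)butyl]phenoxy]trimethylsilane
Product: 10 3,5-bis(benzyloxy)-4-[3-methyl-3-(trimethylsilyloxy)butyl]-2-(trimethylsilyl)phenyl trifluoromethanesulfonate, via lithium ortho-silylphenoxide 9 (not isolated)
Conditions: n-BuLi (1.05 equiv), THF, −100 to −78 °C; then Tf2O, −100 to −78 °C; aq NaHCO3
Reagents that add atoms: trifluoromethanesulfonic anhydride O=S(=O)(OS(=O)(=O)C(F)(F)F)C(F)(F)F
Why: Bromine–lithium exchange followed by the anionic oxygen-to-carbon silyl shift (retro-Brook rearrangement) gives the lithium ortho-silylphenoxide, which is triflated in the same flask; this is the standard entry to ortho-silylaryl triflates, and exchange far outruns deprotonation of the benzyl ethers at this temperature.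

Step 8
Reactants: 11 2,4-dihydroxyphenylacetic acid
Product: 12 methyl 2-(2,4-dihydroxyphenyl)acetate
Conditions: MeOH, H2SO4 (cat.), reflux
Reagents that add atoms: methanol CO
Why: Fischer esterification in a large excess of methanol keeps the ortho-hydroxy acid as the open methyl ester and not as the benzofuranone lactone.

Step 9
Reactants: 12 methyl 2-(2,4-dihydroxyphenyl)acetate
Product: 13 methyl 2-[2,4-bis(benzyloxy)phenyl]acetate
Conditions: BnBr (2.4 equiv), K2CO3, DMF, rt
Reagents that add atoms: benzyl bromide BrCc1ccccc1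
Why: Williamson ether synthesis with a carbonate base alkylates both phenoxides and is too mild to enolise the ester.

Step 10
Reactants: 13 methyl 2-[2,4-bis(benzyloxy)phenyl]acetate; 14 methyl formate
Product: 15 methyl (Z)-2-[2,4-bis(benzyloxy)phenyl]-3-hydroxyprop-2-enoate
Conditions: NaH (3 equiv), 14 (excess), THF, 0 °C to rt; then aq HCl to pH 3
Reagents that add atoms: none
Why: Crossed Claisen condensation with the non-enolisable formate is driven to completion by formation of the sodium enolate, and acidification should give the alpha-formyl ester mainly as its hydrogen-bonded Z-enol; the formyl carbon is the future C2.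

Step 11
Reactants: 10 3,5-bis(benzyloxy)-4-[3-methyl-3-(trimethylsilyloxy)butyl]-2-(trimethylsilyl)phenyl trifluoromethanesulfonate; 15 methyl (Z)-2-[2,4-bis(benzyloxy)phenyl]-3-hydroxyprop-2-enoate
Product: 18 5,7-bis(benzyloxy)-3-[2,4-bis(benzyloxy)phenyl]-6-(3-hydroxy-3-methylbutyl)-4H-chromen-4-one, via aryne 16 (not isolated), via isoflavone silyl ether 17 (not isolated)
Conditions: CsF (4 equiv), THF, 65 °C, 10 in slight excess (1.3 equiv); filter; then PPTS (cat.), MeOH, rt
Reagents that add atoms: none
Why: Proposed new method: CsF removes the aryl trimethylsilyl group of 10 and triflate departs to give aryne 16, while fluoride also converts 15 into its cesium enolate; the enolate oxygen adds to the aryne carbon remote from the flanking benzyloxy group (the future C8a), and the aryl anion thus placed at the future C4a attacks the ester carbonyl held cis to that oxygen, expelling methoxide. The closest known reaction type is the fluoride-induced annulation of methyl salicylates with ortho-silylaryl triflates to xanthones (oxygen addition to the aryne, then intramolecular acyl substitution), of which this is the acyclic, vinylogous enol case. Ring C is closed by a 6-exo-trig acyl substitution that forms C4–C4a after the intermolecular O1–C8a bond. No stereocentre is formed and the enol geometry is not inherited, because the enolate equilibrates and only the form with oxygen and ester cis can cyclise. Oxygen- over carbon-arylation is favoured because the alpha carbon already carries the ortho-substituted ring B (carbon attack would build a quaternary centre) and the oxygen of a cesium enolate in THF is exposed; attack at C8a and not C4a is secured by the C5 benzyloxy group, which by induction and distortion of the aryne steers nucleophiles to the distal carbon, and THF with excess CsF favours acyl capture over protonation of the aryl anion. PPTS in methanol then cleaves the tertiary silyl ether of 17.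

Step 12
Reactants: 18 5,7-bis(benzyloxy)-3-[2,4-bis(benzyloxy)phenyl]-6-(3-hydroxy-3-methylbutyl)-4H-chromen-4-one
Product: 19 5,7-dihydroxy-3-(2,4-dihydroxyphenyl)-6-(3-hydroxy-3-methylbutyl)-4H-chromen-4-one (luteone hydrate)
Conditions: H2 (1 atm), palladium on carbon (Pd/C, 10%), EtOAc/MeOH, rt; followed by HPLC and halted when the last benzyl ether is gone; neutral filtration
Reagents that add atoms: none
Why: Catalytic hydrogenolysis of aryl benzyl ethers is much faster than saturation of the conjugated C2=C3 bond of the pyranone, so stopping at full debenzylation should give the target, and the neutral medium avoids acid-induced cyclisation of the tertiary alcohol onto a neighbouring phenol.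

Compound list
1 | 3,5-bis(benzyloxy)phenol | Oc1cc(OCc2ccccc2)cc(OCc2ccccc2)c1 | starting material
2 | 2,6-bis(benzyloxy)-4-hydroxybenzaldehyde | O=Cc1c(OCc2ccccc2)cc(O)cc1OCc1ccccc1 | intermediate
3 | methyl (triphenylphosphoranylidene)acetate | COC(=O)C=P(c1ccccc1)(c1ccccc1)c1ccccc1 | starting material
4 | methyl (E)-3-[2,6-bis(benzyloxy)-4-hydroxyphenyl]prop-2-enoate | COC(=O)/C=C/c1c(OCc2ccccc2)cc(O)cc1OCc1ccccc1 | intermediate
5 | methyl 3-[2,6-bis(benzyloxy)-4-hydroxyphenyl]propanoate | COC(=O)CCc1c(OCc2ccccc2)cc(O)cc1OCc1ccccc1 | intermediate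
6 | 4-[2,6-bis(benzyloxy)-4-hydroxyphenyl]-2-methylbutan-2-ol | CC(C)(O)CCc1c(OCc2ccccc2)cc(O)cc1OCc1ccccc1 | intermediate
7 | 4-[2,6-bis(benzyloxy)-3-bromo-4-hydroxyphenyl]-2-methylbutan-2-ol | CC(C)(O)CCc1c(OCc2ccccc2)cc(O)c(Br)c1OCc1ccccc1 | intermediate
8 | [3,5-bis(benzyloxy)-2-bromo-4-[3-methyl-3-(trimethylsilyloxy)butyl]phenoxy]trimethylsilane | CC(C)(O[Si](C)(C)C)CCc1c(OCc2ccccc2)cc(O[Si](C)(C)C)c(Br)c1OCc1ccccc1 | intermediate
9 | lithium 3,5-bis(benzyloxy)-4-[3-methyl-3-(trimethylsilyloxy)butyl]-2-(trimethylsilyl)phenoxide (not isolated) | [Li+].CC(C)(O[Si](C)(C)C)CCc1c(OCc2ccccc2)cc([O-])c([Si](C)(C)C)c1OCc1ccccc1 | intermediate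
10 | 3,5-bis(benzyloxy)-4-[3-methyl-3-(trimethylsilyloxy)butyl]-2-(trimethylsilyl)phenyl trifluoromethanesulfonate | CC(C)(O[Si](C)(C)C)CCc1c(OCc2ccccc2)cc(OS(=O)(=O)C(F)(F)F)c([Si](C)(C)C)c1OCc1ccccc1 | intermediate
11 | 2,4-dihydroxyphenylacetic acid | OC(=O)Cc1ccc(O)cc1O | starting material
12 | methyl 2-(2,4-dihydroxyphenyl)acetate | COC(=O)Cc1ccc(O)cc1O | intermediate
13 | methyl 2-[2,4-bis(benzyloxy)phenyl]acetate | COC(=O)Cc1ccc(OCc2ccccc2)cc1OCc1ccccc1 | intermediate
14 | methyl formate | COC=O | starting material
15 | methyl (Z)-2-[2,4-bis(benzyloxy)phenyl]-3-hydroxyprop-2-enoate | COC(=O)/C(=C\O)c1ccc(OCc2ccccc2)cc1OCc1ccccc1 | intermediate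
16 | 3,5-bis(benzyloxy)-4-[3-methyl-3-(trimethylsilyloxy)butyl]benzyne (not isolated) | CC(C)(O[Si](C)(C)C)CCC1=C(OCc2ccccc2)C#CC=C1OCc1ccccc1 | intermediate
17 | 5,7-bis(benzyloxy)-3-[2,4-bis(benzyloxy)phenyl]-6-[3-methyl-3-(trimethylsilyloxy)butyl]-4H-chromen-4-one (not isolated) | CC(C)(O[Si](C)(C)C)CCc1c(OCc2ccccc2)cc2occ(-c3ccc(OCc4ccccc4)cc3OCc3ccccc3)c(=O)c2c1OCc1ccccc1 | intermediate
18 | 5,7-bis(benzyloxy)-3-[2,4-bis(benzyloxy)phenyl]-6-(3-hydroxy-3-methylbutyl)-4H-chromen-4-one | CC(C)(O)CCc1c(OCc2ccccc2)cc2occ(-c3ccc(OCc4ccccc4)cc3OCc3ccccc3)c(=O)c2c1OCc1ccccc1 | intermediate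
19 | 5,7-dihydroxy-3-(2,4-dihydroxyphenyl)-6-(3-hydroxy-3-methylbutyl)-4H-chromen-4-one (luteone hydrate) | CC(C)(O)CCc1c(O)cc2occ(-c3ccc(O)cc3O)c(=O)c2c1O | target

Total step count: 12.
Longest linear sequence: 9 steps (steps 1 to 7, then 11 and 12, from compound 1).

Steps most likely to fail

Step 11 (proposed new method). The ambident enolate may arylate at carbon instead of oxygen, or the aryl anion may be protonated before it reaches the ester, so that ring C does not close. The fallback uses known chemistry, sets out from 13 (together with 10) and returns at 18. Saponification of 13 (LiOH, THF/H2O) gives 2-[2,4-bis(benzyloxy)phenyl]acetic acid F1. F1 and 10 with CsF in THF at 125 °C (sealed tube) should undergo the known insertion of an aryne into the C–O bond of a carboxylic acid. The carboxylate, which has no nucleophilic carbon, adds through oxygen at the same distal aryne carbon and the aryl anion takes over the acyl group. This gives the ortho-hydroxy deoxybenzoin 1-{2,4-bis(benzyloxy)-6-hydroxy-3-[3-methyl-3-(trimethylsilyloxy)butyl]phenyl}-2-[2,4-bis(benzyloxy)phenyl]ethan-1-one F2. PPTS in MeOH frees the tertiary alcohol to give 1-[2,4-bis(benzyloxy)-6-hydroxy-3-(3-hydroxy-3-methylbutyl)phenyl]-2-[2,4-bis(benzyloxy)phenyl]ethan-1-one F3. Heating F3 with N,N-dimethylformamide dimethyl acetal in toluene supplies C2 as an enaminone, which cyclises with loss of dimethylamine to 18 (the classical deoxybenzoin route to isoflavones).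

Step 7. The oxygen-to-carbon silyl migration may stay incomplete, or Tf2O may react with the tertiary silyl ether instead of the hindered lithium phenoxide. The fallback sets out from 6 and returns at 10 by carbamate-directed ortho-silylation, which needs neither the bromide nor Tf2O. Phenol 6 with isopropyl isocyanate and catalytic Et3N in CH2Cl2 gives 3,5-bis(benzyloxy)-4-(3-hydroxy-3-methylbutyl)phenyl N-(propan-2-yl)carbamate F4; the tertiary alcohol reacts far more slowly. TMSOTf and TMEDA in Et2O silylate the N–H and the tertiary O–H in the flask to 3,5-bis(benzyloxy)-4-[3-methyl-3-(trimethylsilyloxy)butyl]phenyl N-(propan-2-yl)-N-(trimethylsilyl)carbamate F5, which is not isolated. n-BuLi/TMEDA at −78 °C lithiates the ring carbon between the carbamate and a benzyloxy group, and TMSCl quenches it. Bicarbonate work-up hydrolyses the N–Si bond and should give 3,5-bis(benzyloxy)-4-[3-methyl-3-(trimethylsilyloxy)butyl]-2-(trimethylsilyl)phenyl N-(propan-2-yl)carbamate F6. DBU and Et2NH in MeCN at 40 °C cleave the carbamate, and PhNTf2 triflates the released phenoxide to 10.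

Step 1. The formylation may show poor selectivity between the carbons para and ortho to the hydroxyl, with loss of material in the isomer separation. The fallback sets out from 1 and returns at 2 by directed ortho-metalation, which fixes the regiochemistry. Silylation of 1 (TIPSCl, imidazole, DMF) gives [3,5-bis(benzyloxy)phenoxy]tri(propan-2-yl)silane F7. n-BuLi in THF at 0 °C lithiates the carbon between the two benzyloxy groups; the bulky, weakly directing silyloxy group keeps its own ortho positions unreactive. A DMF quench gives 2,6-bis(benzyloxy)-4-[tri(propan-2-yl)silyloxy]benzaldehyde F8, and TBAF in THF at 0 °C releases 2.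

Further compounds
F1 | step 11 | 2-[2,4-bis(benzyloxy)phenyl]acetic acid | OC(=O)Cc1ccc(OCc2ccccc2)cc1OCc1ccccc1
F2 | step 11 | 1-{2,4-bis(benzyloxy)-6-hydroxy-3-[3-methyl-3-(trimethylsilyloxy)butyl]phenyl}-2-[2,4-bis(benzyloxy)phenyl]ethan-1-one | CC(C)(O[Si](C)(C)C)CCc1c(OCc2ccccc2)cc(O)c(C(=O)Cc2ccc(OCc3ccccc3)cc2OCc2ccccc2)c1OCc1ccccc1
F3 | step 11 | 1-[2,4-bis(benzyloxy)-6-hydroxy-3-(3-hydroxy-3-methylbutyl)phenyl]-2-[2,4-bis(benzyloxy)phenyl]ethan-1-one | CC(C)(O)CCc1c(OCc2ccccc2)cc(O)c(C(=O)Cc2ccc(OCc3ccccc3)cc2OCc2ccccc2)c1OCc1ccccc1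
F4 | step 7 | 3,5-bis(benzyloxy)-4-(3-hydroxy-3-methylbutyl)phenyl N-(propan-2-yl)carbamate | CC(C)NC(=O)Oc1cc(OCc2ccccc2)c(CCC(C)(C)O)c(OCc2ccccc2)c1
F5 | step 7 | 3,5-bis(benzyloxy)-4-[3-methyl-3-(trimethylsilyloxy)butyl]phenyl N-(propan-2-yl)-N-(trimethylsilyl)carbamate | CC(C)N(C(=O)Oc1cc(OCc2ccccc2)c(CCC(C)(C)O[Si](C)(C)C)c(OCc2ccccc2)c1)[Si](C)(C)C
F6 | step 7 | 3,5-bis(benzyloxy)-4-[3-methyl-3-(trimethylsilyloxy)butyl]-2-(trimethylsilyl)phenyl N-(propan-2-yl)carbamate | CC(C)NC(=O)Oc1cc(OCc2ccccc2)c(CCC(C)(C)O[Si](C)(C)C)c(OCc2ccccc2)c1[Si](C)(C)C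
F7 | step 1 | [3,5-bis(benzyloxy)phenoxy]tri(propan-2-yl)silane | CC(C)[Si](Oc1cc(OCc2ccccc2)cc(OCc2ccccc2)c1)(C(C)C)C(C)C
F8 | step 1 | 2,6-bis(benzyloxy)-4-[tri(propan-2-yl)silyloxy]benzaldehyde | CC(C)[Si](Oc1cc(OCc2ccccc2)c(C=O)c(OCc2ccccc2)c1)(C(C)C)C(C)C
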